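- We ask how strongly the rate of making J in the flask answers to the charge of E at the moment when 50% of X is converted.

- cedar: X 0.20 M; E 0.20 M; G 45 mM; run made earlier
- flask: X 0.20 M; E 0.200 M; G 30 mM; volume of the second phase over the first 1.0

- cedar (time / h: J / %, X / %): 0.833: 7, 90; 2.00: 20, 79; 2.50: 24, 69; 4.00: 37, 62; 5.00: 38, 58

(each reading ± 2 percentage points)

- charges count per volume of the first phase; a concentration in a rate is the amount of a species over the volume of its own phase; every rate counts per litre of the first phase
- the earlier runs hold the two phases in the same ratio of volumes as the flask asked about
- no earlier run changes the charge of G; that part of a forecast is a guess
- no earlier run changes the charge of E; that part of a forecast is a guess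

1. apparent order in E when 50% of the X are converted (percent change of the rate of making J for one percent more E charged)

- **First instants.** We assume that each X converted takes one E with it. At the start of the flask nothing has been used, so one percent more E charged is one percent more E present.
- **The middle, read on the cedar run.** We replace each stretch of curve by its mean. Up to 2.50 h, J forms at 0.0960 /h as a fraction of the charge, with a mean X of 88.0%, taking X as the charge less J. From there to 5.00 h, J forms at 0.0560 /h, with a mean X of 69.0%. So the rate falls further than X does.
- **Our reading of the local order.** X and E start equal in the cedar run and, on that assumption, fall together, so we give X an order of one and lay the rest on E. That leaves a local order of 1.22 in the E present. This reading is rough, with a scatter of 2 percentage points on a late gain of 14 points, and carrying it to the flask is a guess.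
- **The moment asked about.** In the flask, E present is the charge less what X has taken, about 0.100 M. One percent more charge therefore lifts E present by more than one percent. We call this the charge lever, the percent change of E present at a fixed conversion for one percent more E charged, which is the charge of E over the E left: 2.00. At fixed conversion, we take apparent order as lever times local order, so our reckoning gives 2.43.
- The forecast stands lower than our reckoning, at 0.6 within 0.15 to 1.3, and calls itself “an extrapolation, because E was never varied”.
- The flask reaches 50% conversion at 10.8 h and gives an apparent order of 1.6.

    G + E ⇌ Q + D (K = 0.390, k = 0.00230 /M/s)
    X + Q → J + G (k = 0.00220 /M/s)
    X + Q → L (k = 1.40 × 10⁻⁴ /M/s)

- Dividing by the lever leaves the flask a local order of 0.782. Part of that local order comes from the falling back of Q + D to G + E, a step that sets E against D. In the same run with that step taken away, the apparent order is 1.1, and the same lever turns this into a local order of 0.534.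

Readings and results come from a simulation for an exercise; scatter was added.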